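# Proposed synthesis of (2R)-2-[8-hydroxy-2,2-dimethyl-7-(3-methylbut-2-en-1-yl)-2H-chromen-6-yl]chroman-7-ol (26)

## The problem

The target 26 is a flavan. Ring A is resorcinol-derived and carries the 7-hydroxyl, ring C is a saturated pyran (O1, C2, C3, C4), and ring B on C2 is substituted at five of its six positions: C1' bears C2, C2' a prenyl group, C3' a free hydroxyl, and O4'/C5' are bridged by a 2,2-dimethyl-2H-pyran (ring D). The only stereocentre is C2 (R), a benzylic carbon that also bears O1. No second centre can relay or correct it, so it must be set by a catalyst and then kept through every later step. Keeping it is the main difficulty, because C2–O1 is a para-alkoxybenzylic aryl ether (through O4'). Acid can ionise it, a free 4'-phenoxide can expel O1 by forming a para-quinone methide, and hydrogenolysis catalysts can cleave it. Ring B adds a regiochemical problem: the prenyl group must enter the crowded C2' position while the pyran bridges O4' and C5'. A prenyl group beside a free phenol also cyclises under acid, and once either ring B alkene is present hydrogenation is excluded. Two features of the structure open a short solution. C3 and C4 are plain methylene groups, so the C3–C4 bond can be made as an alkene from a vinyl group on C4a of ring A and a vinyl group on C2, which makes O1–C2 an allylic aryl ether bond open to asymmetric allylic substitution. O3' and O4' each have exactly one free ortho position (C2' and C5'), so both carbon substituents of ring B can be delivered from oxygen by sigmatropic rearrangement.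

## Retrosynthesis

**C2'–prenyl bond.** After the silyl ether of 25 is taken off last (26 from 25), the prenyl C–C bond is cut back to the 3'-O-(1,1-dimethylallyl) ether 23, which rearranges through dienone 24. Direct C-prenylation of phenol 21 would have to distinguish C2' from C6' and from ring A. A metalation at C2' would compete with C8 of ring A (between two oxygens) and with the benzylic C2–H. The tethered [3,3] shift can only reach C2', because the other ortho position of O3' is C4'. Ether 23 comes from alkyne 22 by semihydrogenation, and 22 from phenol 21 and the propargyl carbonate 16, which is made in one step from alkynol 15. The forward reaction must tolerate a hindered terminus and must leave the 3'-hydroxyl free, which it does by design.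

**Ring D (C5'–C bond, then O4'-to-carbon ring closure).** Phenol 21 is unmasked from methoxymethyl ether 19 through silyl ether 20. The pyran of 19 is cut at C5' back to the 4'-O-(1,1-dimethylpropargyl) ether 17, which rearranges through allenylphenol 18. O4' again has a single free ortho position, so the propargyl Claisen cascade is regiospecific. Ether 17 comes from phenol 14 and the same carbonate 16. The precursor 14 is a plain flavan with a differentiated catechol, and the forward O-alkylation has to be run cold because 14 has a free 4'-hydroxyl para to C1'.

**Saturation of C3–C4 and release of O4'.** Phenol 14 comes from benzyl ether 13 by hydrogenolysis, and 13 from 2H-chromene 12 by alkene reduction. The unsaturation is added in the retrosynthetic direction because it makes the C3–C4 bond accessible by metathesis. Both operations are placed before any ring B alkene exists, so no chemoselectivity between alkenes is asked for. The reduction must not move the double bond toward C2 and must not break the allylic C2–O1 bond, which points to diimide and away from a metal surface.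

**C3=C4 (key disconnection).** Chromene 12 is opened across C3=C4 to diene 11. The neighbouring cuts are weaker. Closing O1–C2 from a 1,3-diarylpropanol would pass through an ionisable para-alkoxybenzylic centre. Closing C4–C4a by Friedel–Crafts chemistry needs acid beside the same centre. The metathesis touches no bond to C2, runs under neutral conditions, and its precursor is an acyclic ether with two terminal alkenes in which O1–C2 and the stereocentre are already in place.

**O1–C2 and the stereocentre.** Diene 11 is cut at O1–C2 into cinnamyl carbonate 6 and vinylphenol 9, joined through aryloxide 10 by iridium-catalysed asymmetric allylic etherification. This is convergent (two fragments of similar size) and sets C2 by catalyst control in the bond-forming step. The vinyl group is installed on ring A before the etherification, not after it. An aryloxide bearing an ortho-formyl group would be a weaker nucleophile and a better leaving group, and the electron-rich 1-arylallyl ether could then re-ionise and lose branched selectivity and enantiomeric purity.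

**Fragments.** Carbonate 6 goes back through alcohol 5, ester 4 and aldehyde 3 to 2 and 1. The two catechol oxygens are told apart by the higher acidity of the hydroxyl para to the formyl group. Vinylphenol 9 goes back through 8 to 7, where the hydrogen bond of the 2-hydroxyl to the formyl group leaves the 4-hydroxyl to be silylated. Carbonate 16 is the O-methoxycarbonyl derivative of the commercial alkynol 15.

## Roads not taken

Alternative 1: Ring C would be cut at O1–C2 and C3–C4 at once, with an extra formyl carbon on C3. In the forward step a diarylprolinol silyl ether activates the fully decorated ring B enal A2 as an iminium ion. The phenol oxygen of salicylaldehyde A3 adds to the β-carbon, the enamine condenses with the aryl aldehyde, and dehydration gives chromene-3-carbaldehyde A1. The merits are real: two ring bonds and the stereocentre form in one metal-free operation, the route is convergent, and ring B arrives complete so no rearrangement chemistry follows ring closure. The weak points are specific to this target. The oxa-Michael addition is reversible, and A2 is a poor acceptor because its aryl group is electron-rich and ortho-substituted, so rate and enantiomeric purity are both at risk. A1 carries a carbon the target lacks, so a decarbonylation is needed, and C3=C4 must be reduced beside the prenyl and pyran alkenes. Two methoxymethyl ethers would then have to leave under acid next to an ortho-prenyl phenol and the ionisable C2–O1 bond. A2 itself needs both Claisen sequences and a chain extension before the key step. On bonds made per step this road is better than the chosen plan, which spends steps 8 and 9 and two precious-metal catalysts on the same two bonds. The chosen plan offers in return an O1–C2 bond formed irreversibly under catalyst control, no carbon to excise, and a C3=C4 reduction carried out while ring B has no alkene.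

Alternative 2: The cuts are the C2'–CH2 and C5'–C bonds of ring B, made in one thermal operation. Heating the mixed diether A4 would move the allyl group to C2' and the propargyl group to C5', and hydrogen shift and oxa-6π closure would then give A5, which is the same compound as 25. This is an endgame variant and says nothing about ring C or C2, so it would still need a flavan synthesis such as the one proposed here. Its merit is step economy: from 14 it would need about four operations where steps 13 to 18 use six. Its weak points lie in making and heating A4. The 3'-oxygen has to be unmasked and alkylated beside a tertiary propargyl ether that tolerates neither acid nor heat. The allyl unit cannot come from an alkyne by semihydrogenation while the other alkyne is present. The two rearrangements have different thermal thresholds, so the first-formed ortho-prenyl phenol sits at the higher temperature for the whole reaction, where fragmentation and cyclisation compete. In step count this road is better by two. Against that, the chosen plan runs each rearrangement at its own temperature, removes the methoxymethyl group on the robust pyran 19, and makes both ethers from the single carbonate 16.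

Alternative 3: Ring C would be cut at C4–C4a and O1–C2 and assembled from allylic alcohol A6 and phenol A7. A chiral binaphthol-derived phosphoric acid ionises A6 to a vinyl para-quinone methide. A7 attacks its terminal carbon through the position ortho to the hydroxyl, and after re-formation of a quinone methide the phenol oxygen closes onto C2 within the chiral ion pair, giving flavan A8, which is identical with 14. If it worked with high selectivity this would be the shortest road by a wide margin, since it reaches 14 in roughly five operations against eleven and uses no metal. The weak points are constitutional and stereochemical. A7 can attack the benzylic carbon instead of the terminal one, which leads to a 4-arylchroman, and it can react through the position para to its hydroxyl or through oxygen. A monosilylated resorcinol is also a modest nucleophile for this chemistry. Most seriously, A8 keeps the free 4'-hydroxyl, so the acid that closes the ring can reopen it through the same quinone methide, and the enantiomeric purity would be under thermodynamic threat throughout. The chosen plan is longer. It sets against this two ring-forming reactions that can only give the flavan connectivity, a stereocentre fixed irreversibly without acid, and a C2–O1 bond that never meets acid while the 4'-hydroxyl is free.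

Key step: step 9

Remark on the chemistry: the stereocentre encoded in the target is C2 with R configuration (O1 > C1' > C3 > H). The ligand antipode in step 8 is the one that delivers this configuration, expected to be (Ra,R,R) from the usual facial preference of this catalyst family. The configuration of 11 is to be confirmed before going on, and the antipodal ligand used if the sense is opposite.

## Route

Step 1
Reactants: 1 3,4-dihydroxybenzaldehyde
Product: 2 4-(benzyloxy)-3-hydroxybenzaldehyde
Conditions: BnBr (1.05 equiv), NaHCO3, DMF, 40 °C
Reagents that add atoms: benzyl bromide, BrCc1ccccc1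
Why: Williamson etherification; the hydroxyl para to the formyl group is the more acidic one, so a weak base forms only its phenoxide and the 4-O-benzyl ether should result regioselectively.

Step 2
Reactants: 2 4-(benzyloxy)-3-hydroxybenzaldehyde
Product: 3 4-(benzyloxy)-3-(methoxymethoxy)benzaldehyde
Conditions: MOMCl, i-Pr2NEt, CH2Cl2, 0 °C to rt
Reagents that add atoms: chloromethyl methyl ether, COCCl
Why: O-alkylation of the remaining phenol to the acetal; the methoxymethyl ether is inert to the basic, organometallic, reductive and thermal steps that precede its removal in step 15 and is orthogonal to benzyl and silyl.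

Step 3
Reactants: 3 4-(benzyloxy)-3-(methoxymethoxy)benzaldehyde
Product: 4 ethyl (E)-3-[4-(benzyloxy)-3-(methoxymethoxy)phenyl]prop-2-enoate
Conditions: (EtO)2P(O)CH2CO2Et, NaH, THF, 0 °C to rt
Reagents that add atoms: triethyl phosphonoacetate, CCOC(=O)CP(=O)(OCC)OCC
Why: Horner–Wadsworth–Emmons olefination with a stabilised phosphonate anion, which should give the E-cinnamate.

Step 4
Reactants: 4 ethyl (E)-3-[4-(benzyloxy)-3-(methoxymethoxy)phenyl]prop-2-enoate
Product: 5 (E)-3-[4-(benzyloxy)-3-(methoxymethoxy)phenyl]prop-2-en-1-ol
Conditions: i-Bu2AlH (2.2 equiv), CH2Cl2, −78 °C; aqueous potassium sodium tartrate (KNaC4H4O6) work-up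
Reagents that add atoms: none
Why: 1,2-reduction of the conjugated ester by the aluminium hydride to the allylic alcohol with the alkene geometry unchanged.

Step 5
Reactants: 5 (E)-3-[4-(benzyloxy)-3-(methoxymethoxy)phenyl]prop-2-en-1-ol
Product: 6 (E)-3-[4-(benzyloxy)-3-(methoxymethoxy)phenyl]prop-2-en-1-yl methyl carbonate
Conditions: ClCO2Me, pyridine, CH2Cl2, 0 °C
Reagents that add atoms: methyl chloroformate, COC(=O)Cl
Why: O-acylation to the linear E-cinnamyl methyl carbonate, the standard electrophile for iridium-catalysed allylic substitution.

Step 6
Reactants: 7 2,4-dihydroxybenzaldehyde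
Product: 8 2-hydroxy-4-(triisopropylsilyloxy)benzaldehyde
Conditions: i-Pr3SiCl (1.05 equiv), imidazole, CH2Cl2, 0 °C
Reagents that add atoms: triisopropylsilyl chloride, CC(C)[Si](Cl)(C(C)C)C(C)C
Why: Silylation takes the 4-hydroxyl because the 2-hydroxyl is hydrogen-bonded to the formyl group and hindered; the bulky aryl silyl ether should survive every step up to fluoride cleavage in step 19.

Step 7
Reactants: 8 2-hydroxy-4-(triisopropylsilyloxy)benzaldehyde
Product: 9 2-ethenyl-5-(triisopropylsilyloxy)phenol
Conditions: Ph3PCH3Br (2.6 equiv), KOtBu (2.5 equiv), THF, 0 °C to rt; aqueous NH4Cl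
Reagents that add atoms: methyltriphenylphosphonium bromide, C[P+](c1ccccc1)(c1ccccc1)c1ccccc1.[Br-]
Why: Wittig methylenation; the first equivalent of ylide is spent on the phenol, and the resulting phenoxide aldehyde is still methylenated by the excess, a routine way to 2-vinylphenols.

Step 8
Reactants: 9 2-ethenyl-5-(triisopropylsilyloxy)phenol; 6 (E)-3-[4-(benzyloxy)-3-(methoxymethoxy)phenyl]prop-2-en-1-yl methyl carbonate
Product: 11 (R)-1-[4-(benzyloxy)-3-(methoxymethoxy)phenyl]prop-2-en-1-yl 2-ethenyl-5-(triisopropylsilyloxy)phenyl ether, via lithium aryloxide 10 (not isolated)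
Conditions: 9 (1.5 equiv), n-BuLi (1.0 equiv on 9), THF, −78 to 0 °C; then 6, [Ir(cod)Cl]2 (2 mol%), (Ra,R,R)-O,O'-(1,1'-binaphthyl-2,2'-diyl) N,N-bis(1-phenylethyl)phosphoramidite (4 mol%, catalyst pre-activated with n-PrNH2), THF, rt to 40 °C
Reagents that add atoms: none
Why: Iridium-catalysed asymmetric allylic etherification: the cyclometalated iridium–phosphoramidite complex ionises the carbonate to an allyl complex and the aryloxide attacks its substituted terminus from outside the metal, giving the branched ether. C2 is set here by the chiral ligand alone, and the reaction is stopped at full conversion of 6 so that the electron-rich product does not re-ionise.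

Step 9
Reactants: 11 (R)-1-[4-(benzyloxy)-3-(methoxymethoxy)phenyl]prop-2-en-1-yl 2-ethenyl-5-(triisopropylsilyloxy)phenyl ether
Product: 12 (2R)-2-[4-(benzyloxy)-3-(methoxymethoxy)phenyl]-7-(triisopropylsilyloxy)-2H-chromene
Conditions: second-generation Grubbs catalyst (H2IMes)(PCy3)Cl2Ru=CHPh (5 mol%), 1,4-benzoquinone (10 mol%), CH2Cl2 (0.01 M), 40 °C, dark
Reagents that add atoms: none
Why: The ruthenium benzylidene exchanges with one terminal alkene of 11, the new alkylidene adds to the second alkene in an intramolecular [2+2] cycloaddition, and cycloreversion of the ruthenacyclobutane releases 12 and a ruthenium methylidene that carries the chain with loss of ethene. The closest known reaction type is ring-closing metathesis of 2-vinylaryl allyl ethers to 2H-chromenes, 2-aryl members included. Ring C closes as a six-membered ring by forming the endocyclic C3=C4 bond, necessarily cis, from a 1,7-diene whose tether (C4a, C8a, O1, C2) is held in place by the arene. No stereocentre is formed, and no bond to C2, set in step 8, is made or broken. The step needs retention of that centre and of the alkene position, so 1,4-benzoquinone is added to intercept ruthenium hydrides that would move the double bond toward C2 and give the achiral 4H-chromene. Neutral acid-free solvent and 40 °C keep the allylic para-alkoxybenzylic ether from ionising or undergoing Claisen rearrangement, and exclusion of light avoids electrocyclic opening of the 2H-chromene. High dilution favours ring closure over cross-metathesis of the electron-rich styrene, and ring B has no alkene at this stage, so no other ring can close.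

Step 10
Reactants: 12 (2R)-2-[4-(benzyloxy)-3-(methoxymethoxy)phenyl]-7-(triisopropylsilyloxy)-2H-chromene
Product: 13 (2R)-2-[4-(benzyloxy)-3-(methoxymethoxy)phenyl]-7-(triisopropylsilyloxy)chromane
Conditions: 2-nitrobenzenesulfonylhydrazide (excess, in portions), Et3N, CH2Cl2, rt, dark
Reagents that add atoms: none
Why: Diimide reduction: diimide generated at room temperature transfers two hydrogens to C3=C4 through a concerted cyclic transition state. No metal is present, so the double bond cannot migrate toward C2, and neither the allylic C2–O1 bond nor the benzyl ether can be hydrogenolysed.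

Step 11
Reactants: 13 (2R)-2-[4-(benzyloxy)-3-(methoxymethoxy)phenyl]-7-(triisopropylsilyloxy)chromane
Product: 14 2-(methoxymethoxy)-4-[(2R)-7-(triisopropylsilyloxy)chroman-2-yl]phenol
Conditions: H2 (1 atm), 10% Pd/C, EtOAc, rt
Reagents that add atoms: none
Why: Hydrogenolysis of the primary benzyl aryl ether; the secondary cyclic C2–O1 benzylic ether cleaves far more slowly in neutral ethyl acetate, and the reaction is stopped when 13 is consumed. No alkene is present yet.

Step 12
Reactants: 15 2-methylbut-3-yn-2-ol
Product: 16 methyl 2-methylbut-3-yn-2-yl carbonate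
Conditions: n-BuLi (1.0 equiv), THF, −78 °C; then ClCO2Me, −78 °C to rt; distillation
Reagents that add atoms: methyl chloroformate, COC(=O)Cl
Why: O-acylation of the lithium alkoxide: one equivalent of base removes only the hydroxyl proton, which is far more acidic than the alkyne C–H, and the tertiary alkoxide is trapped by the chloroformate. The carbonate is a distillable, storable electrophile that serves both propargylations of the route.

Step 13
Reactants: 14 2-(methoxymethoxy)-4-[(2R)-7-(triisopropylsilyloxy)chroman-2-yl]phenol; 16 methyl 2-methylbut-3-yn-2-yl carbonate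
Product: 17 (2R)-2-[3-(methoxymethoxy)-4-(2-methylbut-3-yn-2-yloxy)phenyl]-7-(triisopropylsilyloxy)chromane
Conditions: 16 (1.5 equiv), DBU, CuCl2·2H2O (1 mol%), MeCN, 0 °C
Reagents that add atoms: none
Why: Copper-catalysed propargylic substitution: the tertiary propargyl carbonate is activated as a copper acetylide and allenylidene-type electrophile, loses methyl carbonate and is captured by the phenoxide at 0 °C. This is a standard way to hindered 1,1-dimethylpropargyl aryl ethers, and the low temperature limits the exposure of the 4'-phenoxide.

Step 14
Reactants: 17 (2R)-2-[3-(methoxymethoxy)-4-(2-methylbut-3-yn-2-yloxy)phenyl]-7-(triisopropylsilyloxy)chromane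
Product: 19 (2R)-2-[8-(methoxymethoxy)-2,2-dimethyl-2H-chromen-6-yl]-7-(triisopropylsilyloxy)chromane, via ortho-allenylphenol 18 (not isolated)
Conditions: o-xylene, 140 °C
Reagents that add atoms: none
Why: Aromatic propargyl Claisen rearrangement to C5', the only free position ortho to O4', then tautomerisation to the allenylphenol, 1,5-hydrogen shift and oxa-6π electrocyclisation, which should give the 2,2-dimethyl-2H-pyran under neutral conditions.

Step 15
Reactants: 19 (2R)-2-[8-(methoxymethoxy)-2,2-dimethyl-2H-chromen-6-yl]-7-(triisopropylsilyloxy)chromane
Product: 21 2,2-dimethyl-6-[(2R)-7-(triisopropylsilyloxy)chroman-2-yl]-2H-chromen-8-ol, via aryl trimethylsilyl ether 20 (not isolated)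
Conditions: Me3SiOTf, 2,2'-bipyridyl, MeCN, 0 °C to rt; then H2O
Reagents that add atoms: none
Why: Silyl triflate and bipyridyl convert an aryl methoxymethyl ether into the aryl trimethylsilyl ether without free acid, and water then hydrolyses it. Protic acid is avoided because it could ionise the para-alkoxybenzylic C2–O1 bond; the bulky silyl ether on ring A should not be touched.

Step 16
Reactants: 21 2,2-dimethyl-6-[(2R)-7-(triisopropylsilyloxy)chroman-2-yl]-2H-chromen-8-ol; 16 methyl 2-methylbut-3-yn-2-yl carbonate
Product: 22 (2R)-2-[2,2-dimethyl-8-(2-methylbut-3-yn-2-yloxy)-2H-chromen-6-yl]-7-(triisopropylsilyloxy)chromane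
Conditions: 16 (1.5 equiv), DBU, CuCl2·2H2O (1 mol%), MeCN, 0 °C
Reagents that add atoms: none
Why: The same copper-catalysed propargylic etherification as in step 13, now on the 3'-hydroxyl; this phenoxide is meta to C1', so it cannot open ring C.

Step 17
Reactants: 22 (2R)-2-[2,2-dimethyl-8-(2-methylbut-3-yn-2-yloxy)-2H-chromen-6-yl]-7-(triisopropylsilyloxy)chromane
Product: 23 (2R)-2-[2,2-dimethyl-8-(2-methylbut-3-en-2-yloxy)-2H-chromen-6-yl]-7-(triisopropylsilyloxy)chromane
Conditions: H2 (1 atm), Pd/CaCO3 poisoned with Pb(OAc)2 (Lindlar catalyst), quinoline, EtOAc, rt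
Reagents that add atoms: none
Why: Semihydrogenation of the terminal alkyne on the poisoned catalyst gives the 1,1-dimethylallyl ether; the cis-disubstituted pyran alkene and the benzylic ether should not react on this catalyst.

Step 18
Reactants: 23 (2R)-2-[2,2-dimethyl-8-(2-methylbut-3-en-2-yloxy)-2H-chromen-6-yl]-7-(triisopropylsilyloxy)chromane
Product: 25 2,2-dimethyl-7-(3-methylbut-2-en-1-yl)-6-[(2R)-7-(triisopropylsilyloxy)chroman-2-yl]-2H-chromen-8-ol, via ortho-prenyl cyclohexadienone 24 (not isolated)
Conditions: o-xylene, 130 °C, sealed tube
Reagents that add atoms: none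
Why: Aromatic Claisen rearrangement: the [3,3] shift can only end at C2', the single free position ortho to O3', and the allyl inversion turns the 1,1-dimethylallyl group into the prenyl group. The dienone tautomerises to the free 3'-phenol, and neutral non-polar conditions suppress ionisation of the tertiary ether and cyclisation of the product.

Step 19
Reactants: 25 2,2-dimethyl-7-(3-methylbut-2-en-1-yl)-6-[(2R)-7-(triisopropylsilyloxy)chroman-2-yl]-2H-chromen-8-ol
Product: 26 (2R)-2-[8-hydroxy-2,2-dimethyl-7-(3-methylbut-2-en-1-yl)-2H-chromen-6-yl]chroman-7-ol
Conditions: n-Bu4NF, AcOH, THF, 0 °C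
Reagents that add atoms: none
Why: Fluoride cleaves the aryl silicon–oxygen bond; acetic acid buffers the phenoxide, and the prenyl group, the pyran alkene and C2 are not involved.

## Compound list

1 | 3,4-dihydroxybenzaldehyde | O=Cc1ccc(O)c(O)c1 | starting material
2 | 4-(benzyloxy)-3-hydroxybenzaldehyde | O=Cc1ccc(OCc2ccccc2)c(O)c1 | intermediate
3 | 4-(benzyloxy)-3-(methoxymethoxy)benzaldehyde | O=Cc1ccc(OCc2ccccc2)c(OCOC)c1 | intermediate
4 | ethyl (E)-3-[4-(benzyloxy)-3-(methoxymethoxy)phenyl]prop-2-enoate | CCOC(=O)/C=C/c1ccc(OCc2ccccc2)c(OCOC)c1 | intermediate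
5 | (E)-3-[4-(benzyloxy)-3-(methoxymethoxy)phenyl]prop-2-en-1-ol | OC/C=C/c1ccc(OCc2ccccc2)c(OCOC)c1 | intermediate
6 | (E)-3-[4-(benzyloxy)-3-(methoxymethoxy)phenyl]prop-2-en-1-yl methyl carbonate | COC(=O)OC/C=C/c1ccc(OCc2ccccc2)c(OCOC)c1 | intermediate
7 | 2,4-dihydroxybenzaldehyde | O=Cc1ccc(O)cc1O | starting material
8 | 2-hydroxy-4-(triisopropylsilyloxy)benzaldehyde | O=Cc1ccc(O[Si](C(C)C)(C(C)C)C(C)C)cc1O | intermediate
9 | 2-ethenyl-5-(triisopropylsilyloxy)phenol | C=Cc1ccc(O[Si](C(C)C)(C(C)C)C(C)C)cc1O | intermediate
10 | lithium 2-ethenyl-5-(triisopropylsilyloxy)phenoxide | [Li+].[O-]c1cc(O[Si](C(C)C)(C(C)C)C(C)C)ccc1C=C | intermediate (not isolated)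
11 | (R)-1-[4-(benzyloxy)-3-(methoxymethoxy)phenyl]prop-2-en-1-yl 2-ethenyl-5-(triisopropylsilyloxy)phenyl ether | COCOc1cc([C@H](Oc2cc(O[Si](C(C)C)(C(C)C)C(C)C)ccc2C=C)C=C)ccc1OCc1ccccc1 | intermediate
12 | (2R)-2-[4-(benzyloxy)-3-(methoxymethoxy)phenyl]-7-(triisopropylsilyloxy)-2H-chromene | COCOc1cc([C@H]2C=Cc3ccc(O[Si](C(C)C)(C(C)C)C(C)C)cc3O2)ccc1OCc1ccccc1 | intermediate
13 | (2R)-2-[4-(benzyloxy)-3-(methoxymethoxy)phenyl]-7-(triisopropylsilyloxy)chromane | COCOc1cc([C@H]2CCc3ccc(O[Si](C(C)C)(C(C)C)C(C)C)cc3O2)ccc1OCc1ccccc1 | intermediate
14 | 2-(methoxymethoxy)-4-[(2R)-7-(triisopropylsilyloxy)chroman-2-yl]phenol | COCOc1cc([C@H]2CCc3ccc(O[Si](C(C)C)(C(C)C)C(C)C)cc3O2)ccc1O | intermediate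
15 | 2-methylbut-3-yn-2-ol | CC(C)(O)C#C | starting material
16 | methyl 2-methylbut-3-yn-2-yl carbonate | COC(=O)OC(C)(C)C#C | intermediate
17 | (2R)-2-[3-(methoxymethoxy)-4-(2-methylbut-3-yn-2-yloxy)phenyl]-7-(triisopropylsilyloxy)chromane | COCOc1cc([C@H]2CCc3ccc(O[Si](C(C)C)(C(C)C)C(C)C)cc3O2)ccc1OC(C)(C)C#C | intermediate
18 | 2-(methoxymethoxy)-6-(3-methylbuta-1,2-dien-1-yl)-4-[(2R)-7-(triisopropylsilyloxy)chroman-2-yl]phenol | COCOc1cc([C@H]2CCc3ccc(O[Si](C(C)C)(C(C)C)C(C)C)cc3O2)cc(C=C=C(C)C)c1O | intermediate (not isolated)
19 | (2R)-2-[8-(methoxymethoxy)-2,2-dimethyl-2H-chromen-6-yl]-7-(triisopropylsilyloxy)chromane | COCOc1cc([C@H]2CCc3ccc(O[Si](C(C)C)(C(C)C)C(C)C)cc3O2)cc2c1OC(C)(C)C=C2 | intermediate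
20 | (2R)-2-[2,2-dimethyl-8-(trimethylsilyloxy)-2H-chromen-6-yl]-7-(triisopropylsilyloxy)chromane | C[Si](C)(C)Oc1cc([C@H]2CCc3ccc(O[Si](C(C)C)(C(C)C)C(C)C)cc3O2)cc2c1OC(C)(C)C=C2 | intermediate (not isolated)
21 | 2,2-dimethyl-6-[(2R)-7-(triisopropylsilyloxy)chroman-2-yl]-2H-chromen-8-ol | Oc1cc([C@H]2CCc3ccc(O[Si](C(C)C)(C(C)C)C(C)C)cc3O2)cc2c1OC(C)(C)C=C2 | intermediate
22 | (2R)-2-[2,2-dimethyl-8-(2-methylbut-3-yn-2-yloxy)-2H-chromen-6-yl]-7-(triisopropylsilyloxy)chromane | C#CC(C)(C)Oc1cc([C@H]2CCc3ccc(O[Si](C(C)C)(C(C)C)C(C)C)cc3O2)cc2c1OC(C)(C)C=C2 | intermediate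
23 | (2R)-2-[2,2-dimethyl-8-(2-methylbut-3-en-2-yloxy)-2H-chromen-6-yl]-7-(triisopropylsilyloxy)chromane | C=CC(C)(C)Oc1cc([C@H]2CCc3ccc(O[Si](C(C)C)(C(C)C)C(C)C)cc3O2)cc2c1OC(C)(C)C=C2 | intermediate
24 | 2,2-dimethyl-7-(3-methylbut-2-en-1-yl)-6-[(2R)-7-(triisopropylsilyloxy)chroman-2-yl]-2H-chromen-8(7H)-one (ring B dienone, both configurations at its sp3 carbon) | O=C1C(CC=C(C)C)C([C@H]2CCc3ccc(O[Si](C(C)C)(C(C)C)C(C)C)cc3O2)=CC2=C1OC(C)(C)C=C2 | intermediate (not isolated)
25 | 2,2-dimethyl-7-(3-methylbut-2-en-1-yl)-6-[(2R)-7-(triisopropylsilyloxy)chroman-2-yl]-2H-chromen-8-ol | CC(C)=CCc1c([C@H]2CCc3ccc(O[Si](C(C)C)(C(C)C)C(C)C)cc3O2)cc2c(c1O)OC(C)(C)C=C2 | intermediate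
26 | (2R)-2-[8-hydroxy-2,2-dimethyl-7-(3-methylbut-2-en-1-yl)-2H-chromen-6-yl]chroman-7-ol | CC(C)=CCc1c([C@H]2CCc3ccc(O)cc3O2)cc2c(c1O)OC(C)(C)C=C2 | target

## Step count and least certain steps

Total: 19 steps. Longest linear sequence: 16 steps (steps 1 to 5, 8 to 11 and 13 to 19). The ring A branch (steps 6 and 7) joins at step 8, and the one-step reagent branch (step 12) joins at steps 13 and 16.

**Step 9 (key step).** The most likely failure is loss of positional and configurational integrity after ring closure. Ruthenium hydrides formed as the catalyst decays can shift C3=C4 toward C2, and a slow closure would let cross-metathesis of the electron-rich styrene compete. The fallback closes ring C at C4–C4a instead and sets out from 6. 4-Bromoresorcinol would be silylated at the hydroxyl remote from bromine (i-Pr3SiCl, imidazole) to give 2-bromo-5-(triisopropylsilyloxy)phenol F1. Deprotonation with n-BuLi gives lithium 2-bromo-5-(triisopropylsilyloxy)phenoxide F2 (not isolated), which with 6 under the conditions of step 8 should give (R)-1-[4-(benzyloxy)-3-(methoxymethoxy)phenyl]prop-2-en-1-yl 2-bromo-5-(triisopropylsilyloxy)phenyl ether F3. Hydroboration of the vinyl group with 9-BBN-H gives the primary B-alkyl-9-borabicyclo[3.3.1]nonane F4 (not isolated). Pd(dppf)Cl2 with aqueous K3PO4 in THF/DMF at 60 °C then closes the ring by intramolecular B-alkyl Suzuki–Miyaura coupling. This comes back to the route at 13 and bypasses steps 9 and 10.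

**Step 8.** The most likely failure is slow turnover with erosion of branched selectivity and enantiomeric purity. The ortho-vinyl aryloxide is hindered, its alkene can occupy a coordination site on iridium, and the electron-rich vinylphenol can be lost by oligomerisation while the product re-ionises during a long reaction. The fallback changes the nucleophile class and installs the vinyl group after the C–O bond; it sets out from 8 and 6. Deprotonation of 8 with n-BuLi gives lithium 2-formyl-5-(triisopropylsilyloxy)phenoxide F5 (not isolated), which is used in place of 10 and should give (R)-2-{1-[4-(benzyloxy)-3-(methoxymethoxy)phenyl]prop-2-en-1-yloxy}-4-(triisopropylsilyloxy)benzaldehyde F6. Wittig methylenation of F6 (Ph3PCH3Br, KOtBu, THF) comes back to the route at 11.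

**Step 10.** The most likely failure is incomplete reduction. Diimide disproportionates faster than it adds to a cis-disubstituted styrenyl alkene next to the tertiary C2, so repeated charges and long exposure of the sensitive chromene would be needed. The fallback is homogeneous hydrogenation with RhCl(PPh3)3 under H2 (1 atm) in benzene/EtOH at room temperature, which does not hydrogenolyse benzyl or allyl ethers readily. It sets out from 12 and comes back at 13 without a new compound.

**Step 13.** The most likely failure is erosion of configuration at C2 during the base-mediated O-alkylation. The 4'-phenoxide of 14 is para to C1' and can reversibly expel O1 by para-quinone methide formation, and a slow alkylation of the hindered phenol lengthens that exposure. The fallback builds ring D without base and sets out from 14. Condensation with 3-methylbut-2-enal in the presence of PhB(OH)2 and AcOH in toluene at reflux with removal of water should bring the enal carbon to C5' and close the pyran by oxa-6π electrocyclisation. It comes back at 19 and replaces steps 13 and 14 without a new isolated compound; step 12 is still needed to supply 16 for step 16.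

**Step 18.** The most likely failure is fragmentation of the tertiary allyl ether (loss of the C5 unit back to the phenol) outrunning a [3,3] shift into the crowded C2' position, with acid-traced cyclisation of the ortho-prenyl phenol as a second drain. The fallback forms the C2'–C bond by directed ortho-metalation and sets out from 19. Lithiation at C2', the only hydrogen-bearing position ortho to the methoxymethoxy group (n-BuLi, TMEDA, THF, −20 °C), transmetalation with CuBr·SMe2 and alkylation with prenyl bromide should give (2R)-2-[8-(methoxymethoxy)-2,2-dimethyl-7-(3-methylbut-2-en-1-yl)-2H-chromen-6-yl]-7-(triisopropylsilyloxy)chromane F7. The conditions of step 15 then convert F7 through (2R)-2-[2,2-dimethyl-7-(3-methylbut-2-en-1-yl)-8-(trimethylsilyloxy)-2H-chromen-6-yl]-7-(triisopropylsilyloxy)chromane F8 (not isolated) into 25, where it rejoins the route. Competing metalation at C8 of ring A and at the benzylic C2–H is the reason this is not the first choice.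

## Further compounds

F1 | step 9 | 2-bromo-5-(triisopropylsilyloxy)phenol | Oc1cc(O[Si](C(C)C)(C(C)C)C(C)C)ccc1Br
F2 | step 9 | lithium 2-bromo-5-(triisopropylsilyloxy)phenoxide | [Li+].[O-]c1cc(O[Si](C(C)C)(C(C)C)C(C)C)ccc1Br
F3 | step 9 | (R)-1-[4-(benzyloxy)-3-(methoxymethoxy)phenyl]prop-2-en-1-yl 2-bromo-5-(triisopropylsilyloxy)phenyl ether | COCOc1cc([C@H](Oc2cc(O[Si](C(C)C)(C(C)C)C(C)C)ccc2Br)C=C)ccc1OCc1ccccc1
F4 | step 9 | 9-{(R)-3-[4-(benzyloxy)-3-(methoxymethoxy)phenyl]-3-[2-bromo-5-(triisopropylsilyloxy)phenoxy]propyl}-9-borabicyclo[3.3.1]nonane | COCOc1cc([C@H](Oc2cc(O[Si](C(C)C)(C(C)C)C(C)C)ccc2Br)CCB2C3CCCC2CCC3)ccc1OCc1ccccc1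
F5 | step 8 | lithium 2-formyl-5-(triisopropylsilyloxy)phenoxide | [Li+].[O-]c1cc(O[Si](C(C)C)(C(C)C)C(C)C)ccc1C=O
F6 | step 8 | (R)-2-{1-[4-(benzyloxy)-3-(methoxymethoxy)phenyl]prop-2-en-1-yloxy}-4-(triisopropylsilyloxy)benzaldehyde | COCOc1cc([C@H](Oc2cc(O[Si](C(C)C)(C(C)C)C(C)C)ccc2C=O)C=C)ccc1OCc1ccccc1
F0 | step 10 | none | none
F0 | step 13 | none | none
F7 | step 18 | (2R)-2-[8-(methoxymethoxy)-2,2-dimethyl-7-(3-methylbut-2-en-1-yl)-2H-chromen-6-yl]-7-(triisopropylsilyloxy)chromane | COCOc1c(CC=C(C)C)c([C@H]2CCc3ccc(O[Si](C(C)C)(C(C)C)C(C)C)cc3O2)cc2c1OC(C)(C)C=C2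
F8 | step 18 | (2R)-2-[2,2-dimethyl-7-(3-methylbut-2-en-1-yl)-8-(trimethylsilyloxy)-2H-chromen-6-yl]-7-(triisopropylsilyloxy)chromane | C[Si](C)(C)Oc1c(CC=C(C)C)c([C@H]2CCc3ccc(O[Si](C(C)C)(C(C)C)C(C)C)cc3O2)cc2c1OC(C)(C)C=C2
A1 | alternative 1 | target-configured 2-[8-(methoxymethoxy)-2,2-dimethyl-7-(3-methylbut-2-en-1-yl)-2H-chromen-6-yl]-7-(methoxymethoxy)-2H-chromene-3-carbaldehyde | CC(C)=CCc1c([C@H]2C(C=O)=Cc3ccc(OCOC)cc3O2)cc2c(c1OCOC)OC(C)(C)C=C2
A2 | alternative 1 | (E)-3-[8-(methoxymethoxy)-2,2-dimethyl-7-(3-methylbut-2-en-1-yl)-2H-chromen-6-yl]prop-2-enal | CC(C)=CCc1c(/C=C/C=O)cc2c(c1OCOC)OC(C)(C)C=C2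
A3 | alternative 1 | 2-hydroxy-4-(methoxymethoxy)benzaldehyde | O=Cc1ccc(OCOC)cc1O
A4 | alternative 2 | (2R)-2-[3-(2-methylbut-3-en-2-yloxy)-4-(2-methylbut-3-yn-2-yloxy)phenyl]-7-(triisopropylsilyloxy)chromane | C=CC(C)(C)Oc1cc([C@H]2CCc3ccc(O[Si](C(C)C)(C(C)C)C(C)C)cc3O2)ccc1OC(C)(C)C#C
A5 | alternative 2 | 2,2-dimethyl-7-(3-methylbut-2-en-1-yl)-6-[(2R)-7-(triisopropylsilyloxy)chroman-2-yl]-2H-chromen-8-ol | CC(C)=CCc1c([C@H]2CCc3ccc(O[Si](C(C)C)(C(C)C)C(C)C)cc3O2)cc2c(c1O)OC(C)(C)C=C2
A6 | alternative 3 | 1-[4-hydroxy-3-(methoxymethoxy)phenyl]prop-2-en-1-ol (racemic) | C=CC(O)c1ccc(O)c(OCOC)c1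
A7 | alternative 3 | 3-(triisopropylsilyloxy)phenol | Oc1cccc(O[Si](C(C)C)(C(C)C)C(C)C)c1
A8 | alternative 3 | 2-(methoxymethoxy)-4-[(2R)-7-(triisopropylsilyloxy)chroman-2-yl]phenol | COCOc1cc([C@H]2CCc3ccc(O[Si](C(C)C)(C(C)C)C(C)C)cc3O2)ccc1O
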